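## Structural features

The target is an isoflavanone: benzene ring A is fused to a dihydropyranone ring C (O1, C2, C3, C4, C4a, C8a), and benzene ring B is attached through C1′ to C3. Ring A carries a hydroxyl at C7 and a 3-methylbut-2-enyl (prenyl) chain at C6; ring B carries a hydroxyl at C4′ and a prenyl chain at C3′, so each phenol has a prenyl group ortho to it. C3 is the only stereocentre (S); it has no stereogenic neighbour in the target, but it lies between the C4 carbonyl and the C2 methylene and is both benzylic and α to the ketone, so it is lost by enolisation under base and, more slowly, under acid. The prenyl alkenes are fragile towards Brønsted acid (cyclisation onto the neighbouring phenol, addition of hydrogen halides), hydrogenation and electrophilic oxidants, and the free phenols are fragile towards oxidants. The real difficulty is therefore not the skeleton but setting C3 as one enantiomer and then never exposing a C3–H that stands next to a C4 carbonyl to acid or base, while placing both prenyl groups regiospecifically. The feature used is that O1 joins the C2 methylene to the ring A carbon C8a, which is ortho to C4a and hence to the C4 carbon. An open-chain C2–C3–C4 unit with a primary alcohol at C2 and a bromide at C8a can thus be closed at O1–C8a while C4 is still a silylated secondary alcohol, a state in which C3 is an ordinary, non-enolisable benzylic carbon. In that open-chain precursor C3 and C4 are adjacent stereocentres set together by an aldol reaction; only C3 survives into the target.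

## Logic of the disconnections

21 from 20. The two phenolic O–H bonds are traced back to O–Si bonds. The phenols must be masked during the oxidation at C4 and the ring closure, and silyl ethers are chosen because buffered fluoride releases them without Brønsted acid or base. Nothing is gained in skeleton; the demand is that the last step be short, cold and buffered, since C3 is enolisable in both 20 and 21.

20 from 19. The C4 carbonyl is taken back to the secondary alcohol. This removes the acidity of C3–H, so every earlier step may use base. The demand on the forward step is an oxidant that is neither basic nor strongly acidic and spares prenyl groups and aryl silyl ethers.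

19 from 18. The O4–H bond is traced back to an O4–SiEt3 bond, because O4 must be blocked during ring closure. The C4–O bond is para to O7 and ortho to O1 and ionises easily, so the forward step must remove this one silyl group at an acidity no higher than a pyridinium buffer and leave the aryl silyl ethers in place.

18 from 17. The O1–C8a bond is cut. It is the only bond of ring C that can be made without touching C3 or C4, and cutting it opens the heterocycle to an acyclic 1,3-diol derivative, the retron of an aldol reaction. The forward step demands that C–O reductive elimination at palladium outrun β-hydride elimination and that the silyl group on O4 stay where it is.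

17 from 16. The C2 carbinol is traced back to an acyl carbon bonded to the nitrogen of a chiral oxazolidinone. This exposes the aldol adduct and its auxiliary. The forward step demands hydride attack at the exocyclic carbonyl only.

16 from 15. The O–SiEt3 bond at the future C4 is removed to reveal the free aldol. The forward silylation must be fast and non-basic enough to give no retro-aldol cleavage.

15 from 12 and 5. The C3–C4 bond is cut. This is the main simplification: it divides the skeleton into two aryl halves of similar size and creates C3 (with C4) under control of the auxiliary. The forward step demands a Z enolate and attack on the enolate face left open by the benzyl group; only that face selection matters for the target, because C4 becomes planar later.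

12 from 11 and 4. The bond between ring B and its prenyl CH2 is cut. A cross-coupling puts the chain exactly where the halogen stood. The forward step demands transfer of the prenyl unit through its primary carbon, without fluoride and without acidic protons that would destroy 4.

11 from 8 and 9. The N–acyl bond is cut, which separates the auxiliary from the arylacetic acid. The forward step demands acylation at the arylacetyl carbonyl of a mixed anhydride.

8 from 6. The aryl O–Si bond is removed. The forward step must silylate the phenol and leave the carboxylic acid free.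

5 from 3 and 4. The bond between ring A and its prenyl CH2 is cut. The forward step demands that the carbon–iodine bond react and that the carbon–bromine bond, needed at C8a in step 10, survive.

3 from 2. The aryl O–Si bond is removed; the forward step is a plain silylation of a hindered, acidic phenol.

2 from 1. The carbon–iodine bond is cut. The forward step demands iodination at the open position ortho to the hydroxyl and not at the position between hydroxyl and bromine.

## Other disconnections considered

Alternative 1: The cut is double, through C3–C4 and O1–C2, so ring C falls apart into the ring A benzodioxinone A2 and the ring B enol ether A3. In the forward sense, irradiation near 300 nm (or heating) would make A2 lose its ketal carbon as a simple ketone and unveil the ortho-quinone ketene A4. The electron-rich β-carbon of A3 would then attack the ketene carbon while the quinoid oxygen closes onto the methoxy-bearing carbon, a polarised [4+2] addition leading to the 2-methoxyisoflavanone A1.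
- In its favour: two skeletal bonds and the ring are made in one metal-free step, the regiochemistry is dictated by the polarity of both partners, and the two halves are of equal size. In convergence and in bonds made per step it is better than the chosen plan.
- Against it here: A1 would be racemic at C3 and a mixture at C2, and the sensible next move, loss of methanol to the isoflavone A5, flattens C3 altogether. The stereocentre would then have to be created by an enantioselective reduction of the C2=C3 bond beside two trisubstituted alkenes; catalytic hydrogenation threatens these, and transfer hydrogenation over-reduces C4 and calls for reoxidation. Light of this wavelength is also absorbed by the aryl ketone and the styrene, which invites secondary photochemistry.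
- Comparison: structurally it builds ring C faster. Mechanistically it is free of the β-hydride problem of a palladium alkoxide, but it offers no control at C3, whereas the aldol fixes C3 with an auxiliary of reliable sense. In step count the gain at the key step is spent again on elimination, asymmetric reduction and reoxidation, so the totals should be about equal. The final desilylation next to an enolisable C3 is the same hazard in both plans (equal).

Alternative 2: The cut is C2–C3. The precursor is the α-aryl-α-diazo ketone A7, in which ring A carries a methoxy group where O1 will be. With Rh2(PTTL)4 (whichever enantiomer leads to 3S), dinitrogen would be lost at divalent rhodium and the carbenoid carbon C3 is meant to insert into a C–H bond of the O-methyl group, giving the bis(silyl) ether A6 directly.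
- In its favour: the ring, the C2–C3 bond and the stereocentre would arise in one catalytic step at the ketone oxidation level, from a deoxybenzoin-type precursor reachable in few steps by acylation and diazo transfer. A6 is one desilylation from the target. In step economy, in atom economy (no auxiliary, no redox detour at C4) and in the number of steps after the key step it is better than the chosen plan.
- Against it here: a methyl C–H bond is the least reactive kind for carbenoid insertion and the closure is six-membered, while the lone pair of the same methoxy oxygen sits in a five-membered relationship to the carbenoid carbon. Ylide formation followed by a 1,2-shift is therefore the expected competitor. The two prenyl alkenes offer cyclopropanation and allylic insertion as further outlets. Enantiocontrol with this catalyst family is better founded for diazo esters than for diazo ketones.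
- Comparison: structurally more direct. Mechanistically far less secure in chemoselectivity, with stereocontrol resting on an unproven catalyst–substrate match instead of an auxiliary. The product would carry the enolisable C3–H from the moment it forms, as 20 does in the chosen plan (equal). It would be shorter by several steps.

Alternative 3: The cut is C3–C4. The precursor A9 is a racemic benzylic chloride linked through C2–O1 to a ring A acid chloride. NiCl2(dme), a chiral bis(oxazoline) and zerovalent manganese (Mn powder) as terminal reductant would join the acyl carbon C4 to the benzylic carbon C3 and give the diacetate A8.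
- In its favour: the coupling is enantioconvergent, because the benzylic carbon passes through a radical and both enantiomers of the chloride can end as one enantiomer of product. Ring and stereocentre are made together at the ketone oxidation level under non-basic reducing conditions that an α-aryl ketone tolerates. The racemic precursor should be quick to assemble by O-alkylation of a salicylate. In step count and in needing no stoichiometric auxiliary it is better than the chosen plan, and in keeping C3 safe during the key step it is at least its equal.
- Against it here: the reaction type is established for two separate partners, and a ring-closing version to a six-membered ketone with an ortho-alkoxy acid chloride is an extrapolation. The benzylic radical or benzylnickel species carries an aryloxy group in the β-position, and its expulsion is a plausible competing path. An acid chloride would have to be made and handled beside a benzylic chloride and two acid-sensitive prenyl groups. The acetates must finally be removed with a nucleophile or base next to the enolisable C3, a harsher last step than buffered fluoride on silyl ethers (worse).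
- Comparison: structurally it forms a C–C bond of the ring and the stereocentre at once instead of a C–O bond. Mechanistically it trades a well-understood C–O reductive elimination for a radical–nickel sequence whose intramolecular course and level of induction are open. It would be the shorter route.

Key step: step 10

Remarks on the chemistry:
- Stereochemical bookkeeping: the target is (3S). The same spatial arrangement corresponds to (3S,4R) (3,4-trans) in 18 and 19, to (2S,3R) in 17 and to (2R,3R) in 14, 15 and 16. The change of descriptor at the ring B-bearing carbon between 16 and 17 is only a priority switch when the acyl carbon becomes CH2OH. This is the syn aldol expected from a (4R)-benzyl oxazolidinone, so 9 must be the R enantiomer. The structures are otherwise mutually consistent and none had to be corrected.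
- Protecting groups: the phenols are carried as triisopropylsilyl ethers and not as acetal ethers. Acetal ethers would have to be split with Brønsted acid after the C4 ketone exists, the one situation the target tolerates worst (enolisation at C3, cyclisation of prenyl onto phenol). O4 carries a triethylsilyl group, which comes off under pyridine-buffered fluoride that neither ionises the C4–O bond nor touches aryl triisopropylsilyl ethers.
- Assumption: 4 and 9 are taken as catalogue reagents, and 4 is assumed to deliver the prenyl group through its primary carbon under palladium catalysis, as allylic stannanes that pass through an η3-allyl palladium species normally do.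

## Steps

Step 1
Reactants: 1 2-bromo-4-hydroxybenzaldehyde
Product: 2 2-bromo-4-hydroxy-5-iodobenzaldehyde
Conditions: NIS, AcOH, rt
Reagents that add atoms: N-iodosuccinimide, O=C1CCC(=O)N1I
Why: Electrophilic aromatic iodination directed ortho to the hydroxyl; the para position is blocked by the formyl group, and of the two ortho positions C5 is open while C3 is wedged between OH and Br.

Step 2
Reactants: 2 2-bromo-4-hydroxy-5-iodobenzaldehyde
Product: 3 2-bromo-5-iodo-4-(triisopropylsilyloxy)benzaldehyde
Conditions: TIPSCl, imidazole, DMF, rt
Reagents that add atoms: chlorotriisopropylsilane, CC(C)[Si](Cl)(C(C)C)C(C)C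
Why: Imidazole-promoted silylation of a phenol; the bulky triisopropylsilyl group is chosen because a silyl ether para to a formyl group is easily displaced at silicon and a smaller group would not last, and because no acidic O–H may remain when the allylic stannane is used.

Step 3
Reactants: 3 2-bromo-5-iodo-4-(triisopropylsilyloxy)benzaldehyde; 4 tributyl(3-methylbut-2-enyl)stannane
Product: 5 2-bromo-5-(3-methylbut-2-enyl)-4-(triisopropylsilyloxy)benzaldehyde
Conditions: Pd2(dba)3 (2.5 mol %), AsPh3 (10 mol %), DMF, 50 °C
Reagents that add atoms: none
Why: Stille coupling; zerovalent palladium inserts into the carbon–iodine bond much faster than into the carbon–bromine bond at this temperature, so the bromide needed for step 10 should be kept. The allylic stannane transmetalates without fluoride, and reductive elimination at the less substituted terminus of the η3-prenyl palladium species should give the linear prenyl chain.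

Step 4
Reactants: 6 3-bromo-4-hydroxyphenylacetic acid
Product: 8 [3-bromo-4-(triisopropylsilyloxy)phenyl]acetic acid, via silyl ester 7 (not isolated)
Conditions: TIPSCl (2.2 equiv), imidazole, DMF, rt; then AcOH/THF/H2O, rt
Reagents that add atoms: chlorotriisopropylsilane, CC(C)[Si](Cl)(C(C)C)C(C)C
Why: Exhaustive silylation followed by selective hydrolysis; a silyl carboxylate is far more labile to aqueous acid than an aryl silyl ether, so only the ester 7 should be cleaved.

Step 5
Reactants: 8 [3-bromo-4-(triisopropylsilyloxy)phenyl]acetic acid; 9 (R)-4-benzyloxazolidin-2-one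
Product: 11 (R)-4-benzyl-3-{[3-bromo-4-(triisopropylsilyloxy)phenyl]acetyl}oxazolidin-2-one, via mixed pivalic anhydride 10 (not isolated)
Conditions: PivCl, Et3N, THF, −20 °C; then LiCl, 9, −20 °C → rt
Reagents that add atoms: none
Why: N-acylation of an oxazolidinone through a mixed anhydride; the pivaloyl carbonyl is shielded by the tert-butyl group, so the LiCl-activated oxazolidinone should attack the arylacetyl carbonyl. Masking the acid as the imide also removes the acidic proton before the stannane is used.

Step 6
Reactants: 11 (R)-4-benzyl-3-{[3-bromo-4-(triisopropylsilyloxy)phenyl]acetyl}oxazolidin-2-one; 4 tributyl(3-methylbut-2-enyl)stannane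
Product: 12 (R)-4-benzyl-3-{[3-(3-methylbut-2-enyl)-4-(triisopropylsilyloxy)phenyl]acetyl}oxazolidin-2-one
Conditions: Pd(PPh3)4 (5 mol %), toluene, 105 °C
Reagents that add atoms: none
Why: Stille allylation of an aryl bromide under neutral, fluoride-free conditions that leave the imide and the aryl silyl ether alone; the linear chain is expected for the same reason as in step 3.

Step 7
Reactants: 12 (R)-4-benzyl-3-{[3-(3-methylbut-2-enyl)-4-(triisopropylsilyloxy)phenyl]acetyl}oxazolidin-2-one; 5 2-bromo-5-(3-methylbut-2-enyl)-4-(triisopropylsilyloxy)benzaldehyde
Product: 15 (4R)-4-benzyl-3-{(2R,3R)-3-[2-bromo-5-(3-methylbut-2-enyl)-4-(triisopropylsilyloxy)phenyl]-3-hydroxy-2-[3-(3-methylbut-2-enyl)-4-(triisopropylsilyloxy)phenyl]propanoyl}oxazolidin-2-one, via Z-boron enolate 13 (not isolated), via boron aldolate 14 (not isolated)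
Conditions: Bu2BOTf, iPr2NEt, CH2Cl2, −78 → 0 °C; then 5, −78 → 0 °C; then pH 7 buffer, MeOH, H2O2, 0 °C
Reagents that add atoms: none
Why: Evans syn aldol; soft enolisation gives the Z enolate 13, which should add to 5 through a Zimmerman–Traxler chair with the two imide carbonyls opposed and the benzyl group of the (R)-auxiliary shielding one enolate face, setting the future C3 and C4 as the (2R,3R) syn pair. Only the face selection at the enolate carbon matters for the target, because the carbinol centre is oxidised in step 12.

Step 8
Reactants: 15 (4R)-4-benzyl-3-{(2R,3R)-3-[2-bromo-5-(3-methylbut-2-enyl)-4-(triisopropylsilyloxy)phenyl]-3-hydroxy-2-[3-(3-methylbut-2-enyl)-4-(triisopropylsilyloxy)phenyl]propanoyl}oxazolidin-2-one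
Product: 16 (4R)-4-benzyl-3-{(2R,3R)-3-[2-bromo-5-(3-methylbut-2-enyl)-4-(triisopropylsilyloxy)phenyl]-2-[3-(3-methylbut-2-enyl)-4-(triisopropylsilyloxy)phenyl]-3-(triethylsilyloxy)propanoyl}oxazolidin-2-one
Conditions: TESOTf, 2,6-lutidine, CH2Cl2, −78 → 0 °C
Reagents that add atoms: triethylsilyl trifluoromethanesulfonate, CC[Si](CC)(CC)OS(=O)(=O)C(F)(F)F
Why: Silylation of a hindered secondary alcohol with a silyl triflate and a non-nucleophilic pyridine base, fast at low temperature, so the adduct should not revert by retro-aldol cleavage or epimerise.

Step 9
Reactants: 16 (4R)-4-benzyl-3-{(2R,3R)-3-[2-bromo-5-(3-methylbut-2-enyl)-4-(triisopropylsilyloxy)phenyl]-2-[3-(3-methylbut-2-enyl)-4-(triisopropylsilyloxy)phenyl]-3-(triethylsilyloxy)propanoyl}oxazolidin-2-one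
Product: 17 (2S,3R)-3-[2-bromo-5-(3-methylbut-2-enyl)-4-(triisopropylsilyloxy)phenyl]-2-[3-(3-methylbut-2-enyl)-4-(triisopropylsilyloxy)phenyl]-3-(triethylsilyloxy)propan-1-ol
Conditions: LiBH4, THF, 0 °C → rt
Reagents that add atoms: none
Why: Reductive removal of the oxazolidinone auxiliary; borohydride should attack the more electrophilic exocyclic imide carbonyl and reduce it to the primary alcohol, releasing 9, while aryl bromide, alkenes and silyl ethers are inert. Neither stereocentre is touched.

Step 10
Reactants: 17 (2S,3R)-3-[2-bromo-5-(3-methylbut-2-enyl)-4-(triisopropylsilyloxy)phenyl]-2-[3-(3-methylbut-2-enyl)-4-(triisopropylsilyloxy)phenyl]-3-(triethylsilyloxy)propan-1-ol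
Product: 18 (3S,4R)-6-(3-methylbut-2-enyl)-3-[3-(3-methylbut-2-enyl)-4-(triisopropylsilyloxy)phenyl]-4-(triethylsilyloxy)-7-(triisopropylsilyloxy)chromane
Conditions: Pd(OAc)2 (5 mol %), rac-2-(di-tert-butylphosphino)-1,1′-binaphthyl (6 mol %), Cs2CO3 (1.5 equiv), toluene, 70 °C
Reagents that add atoms: none
Why: Pd(OAc)2 is reduced in the flask by the phosphine to a monoligated zerovalent palladium species that inserts into the C8a–Br bond of 17; the divalent arylpalladium bromide then binds the primary hydroxyl, Cs2CO3 removes its proton, and C–O reductive elimination from the seven-membered palladacycle forms O1–C8a and returns zerovalent palladium. The closest known reaction type is the Buchwald–Hartwig intramolecular etherification of 3-(2-bromoaryl)propan-1-ols to chromans, applied here to a more substituted chain. Ring C is closed in a six-membered exo mode at the aryl carbon, and the silylated O4, which could only give a four-membered ring, is not free in any case. No stereocentre is formed and none is touched: C3 and C4 keep the arrangement fixed in step 7, because no bond to either is made or broken and, with C4 a silyl ether, C3–H is an unactivated benzylic hydrogen that carbonate cannot remove, so epimerisation, retro-aldol cleavage and elimination have no pathway. The selectivity needed is C–O reductive elimination over β-hydride elimination of the palladium alkoxide, which the bulk of the di-tert-butylphosphino biaryl ligand should secure by accelerating reductive elimination and crowding the vacant site; the single C–Br bond is the only site for oxidative addition, and aryl silyl ethers and prenyl alkenes are inert to zerovalent palladium under these conditions. A weak, insoluble base in toluene at moderate temperature keeps the concentration of free alkoxide low, so the triethylsilyl group should not migrate from O4 to the C2 oxygen.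

Step 11
Reactants: 18 (3S,4R)-6-(3-methylbut-2-enyl)-3-[3-(3-methylbut-2-enyl)-4-(triisopropylsilyloxy)phenyl]-4-(triethylsilyloxy)-7-(triisopropylsilyloxy)chromane
Product: 19 (3S,4R)-6-(3-methylbut-2-enyl)-3-[3-(3-methylbut-2-enyl)-4-(triisopropylsilyloxy)phenyl]-7-(triisopropylsilyloxy)chroman-4-ol
Conditions: HF·pyridine, excess pyridine, THF, 0 °C
Reagents that add atoms: none
Why: Selective desilylation; under pyridine-buffered hydrogen fluoride an alkyl triethylsilyl ether is cleaved at silicon much faster than the far bulkier aryl triisopropylsilyl ethers. The medium is no more acidic than a pyridinium buffer, so it should neither ionise the C4–O bond (para to O7, ortho to O1) nor add to the prenyl alkenes.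

Step 12
Reactants: 19 (3S,4R)-6-(3-methylbut-2-enyl)-3-[3-(3-methylbut-2-enyl)-4-(triisopropylsilyloxy)phenyl]-7-(triisopropylsilyloxy)chroman-4-ol
Product: 20 (3S)-6-(3-methylbut-2-enyl)-3-[3-(3-methylbut-2-enyl)-4-(triisopropylsilyloxy)phenyl]-7-(triisopropylsilyloxy)chroman-4-one
Conditions: Dess–Martin periodinane, pyridine, CH2Cl2, 0 °C → rt; filtration through a short silica pad
Reagents that add atoms: none
Why: Dess–Martin oxidation of a secondary benzylic alcohol by ligand exchange at hypervalent iodine and intramolecular proton removal by acetate; the medium is nearly neutral, so the newly enolisable C3 should keep its configuration, and alkenes and aryl silyl ethers are inert. A non-aqueous work-up avoids contact of 20 with aqueous base.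

Step 13
Reactants: 20 (3S)-6-(3-methylbut-2-enyl)-3-[3-(3-methylbut-2-enyl)-4-(triisopropylsilyloxy)phenyl]-7-(triisopropylsilyloxy)chroman-4-one
Product: 21 (3S)-7-hydroxy-3-[4-hydroxy-3-(3-methylbut-2-enyl)phenyl]-6-(3-methylbut-2-enyl)chroman-4-one
Conditions: TBAF, AcOH (1:1), THF, 0 °C
Reagents that add atoms: none
Why: Fluoride-induced cleavage of aryl silyl ethers, which is fast because phenoxide is a good leaving group at silicon; one equivalent of acetic acid per fluoride protonates the phenoxides as they form and keeps the medium too weakly basic to enolise C3. No Brønsted acid strong enough to cyclise a prenyl group onto its neighbouring phenol is present.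

## Compound list

1 | 2-bromo-4-hydroxybenzaldehyde | O=Cc1ccc(O)cc1Br | starting material
2 | 2-bromo-4-hydroxy-5-iodobenzaldehyde | O=Cc1cc(I)c(O)cc1Br | intermediate
3 | 2-bromo-5-iodo-4-(triisopropylsilyloxy)benzaldehyde | O=Cc1cc(I)c(O[Si](C(C)C)(C(C)C)C(C)C)cc1Br | intermediate
4 | tributyl(3-methylbut-2-enyl)stannane | CCCC[Sn](CCCC)(CCCC)CC=C(C)C | starting material
5 | 2-bromo-5-(3-methylbut-2-enyl)-4-(triisopropylsilyloxy)benzaldehyde | CC(C)=CCc1cc(C=O)c(Br)cc1O[Si](C(C)C)(C(C)C)C(C)C | intermediate
6 | 3-bromo-4-hydroxyphenylacetic acid | OC(=O)Cc1ccc(O)c(Br)c1 | starting material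
7 | triisopropylsilyl [3-bromo-4-(triisopropylsilyloxy)phenyl]acetate (not isolated) | CC(C)[Si](OC(=O)Cc1ccc(O[Si](C(C)C)(C(C)C)C(C)C)c(Br)c1)(C(C)C)C(C)C | intermediate
8 | [3-bromo-4-(triisopropylsilyloxy)phenyl]acetic acid | OC(=O)Cc1ccc(O[Si](C(C)C)(C(C)C)C(C)C)c(Br)c1 | intermediate
9 | (R)-4-benzyloxazolidin-2-one | O=C1N[C@H](Cc2ccccc2)CO1 | starting material
10 | [3-bromo-4-(triisopropylsilyloxy)phenyl]acetic pivalic anhydride (not isolated) | CC(C)(C)C(=O)OC(=O)Cc1ccc(O[Si](C(C)C)(C(C)C)C(C)C)c(Br)c1 | intermediate
11 | (R)-4-benzyl-3-{[3-bromo-4-(triisopropylsilyloxy)phenyl]acetyl}oxazolidin-2-one | O=C(Cc1ccc(O[Si](C(C)C)(C(C)C)C(C)C)c(Br)c1)N1C(=O)OC[C@H]1Cc1ccccc1 | intermediate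
12 | (R)-4-benzyl-3-{[3-(3-methylbut-2-enyl)-4-(triisopropylsilyloxy)phenyl]acetyl}oxazolidin-2-one | CC(C)=CCc1cc(CC(=O)N2C(=O)OC[C@H]2Cc2ccccc2)ccc1O[Si](C(C)C)(C(C)C)C(C)C | intermediate
13 | (Z)-dibutylboron enolate of 12 (not isolated) | CCCCB(CCCC)O/C(=C\c1ccc(O[Si](C(C)C)(C(C)C)C(C)C)c(CC=C(C)C)c1)N1C(=O)OC[C@H]1Cc1ccccc1 | intermediate
14 | O-dibutylboryl derivative of 15, (2R,3R) boron aldolate (not isolated) | CC(C)=CCc1cc([C@H]([C@@H](OB(CCCC)CCCC)c2cc(CC=C(C)C)c(O[Si](C(C)C)(C(C)C)C(C)C)cc2Br)C(=O)N2C(=O)OC[C@H]2Cc2ccccc2)ccc1O[Si](C(C)C)(C(C)C)C(C)C | intermediate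
15 | (4R)-4-benzyl-3-{(2R,3R)-3-[2-bromo-5-(3-methylbut-2-enyl)-4-(triisopropylsilyloxy)phenyl]-3-hydroxy-2-[3-(3-methylbut-2-enyl)-4-(triisopropylsilyloxy)phenyl]propanoyl}oxazolidin-2-one | CC(C)=CCc1cc([C@H]([C@@H](O)c2cc(CC=C(C)C)c(O[Si](C(C)C)(C(C)C)C(C)C)cc2Br)C(=O)N2C(=O)OC[C@H]2Cc2ccccc2)ccc1O[Si](C(C)C)(C(C)C)C(C)C | intermediate
16 | (4R)-4-benzyl-3-{(2R,3R)-3-[2-bromo-5-(3-methylbut-2-enyl)-4-(triisopropylsilyloxy)phenyl]-2-[3-(3-methylbut-2-enyl)-4-(triisopropylsilyloxy)phenyl]-3-(triethylsilyloxy)propanoyl}oxazolidin-2-one | CC(C)=CCc1cc([C@H]([C@@H](O[Si](CC)(CC)CC)c2cc(CC=C(C)C)c(O[Si](C(C)C)(C(C)C)C(C)C)cc2Br)C(=O)N2C(=O)OC[C@H]2Cc2ccccc2)ccc1O[Si](C(C)C)(C(C)C)C(C)C | intermediate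
17 | (2S,3R)-3-[2-bromo-5-(3-methylbut-2-enyl)-4-(triisopropylsilyloxy)phenyl]-2-[3-(3-methylbut-2-enyl)-4-(triisopropylsilyloxy)phenyl]-3-(triethylsilyloxy)propan-1-ol | CC(C)=CCc1cc([C@H]([C@@H](O[Si](CC)(CC)CC)c2cc(CC=C(C)C)c(O[Si](C(C)C)(C(C)C)C(C)C)cc2Br)CO)ccc1O[Si](C(C)C)(C(C)C)C(C)C | intermediate
18 | (3S,4R)-6-(3-methylbut-2-enyl)-3-[3-(3-methylbut-2-enyl)-4-(triisopropylsilyloxy)phenyl]-4-(triethylsilyloxy)-7-(triisopropylsilyloxy)chromane (3,4-trans) | CC(C)=CCc1cc([C@H]2COc3cc(O[Si](C(C)C)(C(C)C)C(C)C)c(CC=C(C)C)cc3[C@@H]2O[Si](CC)(CC)CC)ccc1O[Si](C(C)C)(C(C)C)C(C)C | intermediate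
19 | (3S,4R)-6-(3-methylbut-2-enyl)-3-[3-(3-methylbut-2-enyl)-4-(triisopropylsilyloxy)phenyl]-7-(triisopropylsilyloxy)chroman-4-ol | CC(C)=CCc1cc([C@H]2COc3cc(O[Si](C(C)C)(C(C)C)C(C)C)c(CC=C(C)C)cc3[C@@H]2O)ccc1O[Si](C(C)C)(C(C)C)C(C)C | intermediate
20 | (3S)-6-(3-methylbut-2-enyl)-3-[3-(3-methylbut-2-enyl)-4-(triisopropylsilyloxy)phenyl]-7-(triisopropylsilyloxy)chroman-4-one | CC(C)=CCc1cc([C@H]2COc3cc(O[Si](C(C)C)(C(C)C)C(C)C)c(CC=C(C)C)cc3C2=O)ccc1O[Si](C(C)C)(C(C)C)C(C)C | intermediate
21 | (3S)-7-hydroxy-3-[4-hydroxy-3-(3-methylbut-2-enyl)phenyl]-6-(3-methylbut-2-enyl)chroman-4-one | CC(C)=CCc1cc([C@H]2COc3cc(O)c(CC=C(C)C)cc3C2=O)ccc1O | target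

## Step count and least certain steps

Total step count: 13. Longest linear sequence: 10 steps (from 1 through steps 1, 2, 3 and 7 to 13; the branch from 6 through steps 4, 5, 6 and 7 to 13 is equally long).

Step 10 (key step). The most likely failure is β-hydride elimination from the palladium alkoxide, which would reduce the carbon–bromine bond and oxidise C2, because oxidative addition next to the branched, silyloxy-bearing benzylic carbon is slow and the alkoxide then waits at the metal. A second failure is migration of the triethylsilyl group from O4 to the C2 oxygen under base, after which O4 would chelate palladium and be oxidised. The fallback makes the other ether bond of ring C. It sets out from 17: Miyaura borylation (B2pin2, PdCl2(dppf), KOAc, dioxane, 85 °C) should give (2S,3R)-3-[5-(3-methylbut-2-enyl)-2-(4,4,5,5-tetramethyl-1,3,2-dioxaborolan-2-yl)-4-(triisopropylsilyloxy)phenyl]-2-[3-(3-methylbut-2-enyl)-4-(triisopropylsilyloxy)phenyl]-3-(triethylsilyloxy)propan-1-ol F1. Oxidation of the carbon–boron bond (NaBO3·4H2O, THF/H2O, rt) should give the phenol (2S,3R)-3-[2-hydroxy-5-(3-methylbut-2-enyl)-4-(triisopropylsilyloxy)phenyl]-2-[3-(3-methylbut-2-enyl)-4-(triisopropylsilyloxy)phenyl]-3-(triethylsilyloxy)propan-1-ol F2. A Mitsunobu cyclisation (PPh3, DIAD, THF, 0 °C → rt) would then form O1–C2 by displacement at the primary carbon, touching no stereocentre, and come back to the route at 18.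

Step 3. The most likely failure is loss of site selectivity, because the carbon–bromine bond is activated by the ortho formyl group while the carbon–iodine bond is flanked by the bulky silyl ether; transfer of the prenyl unit through its tertiary terminus or palladium-mediated addition of the stannane to the aldehyde are lesser risks. The fallback replaces palladium and tin by magnesium and copper. It sets out from 3: acetalisation (HC(OMe)3, PPTS, MeOH) should give 1-bromo-2-(dimethoxymethyl)-4-iodo-5-(triisopropylsilyloxy)benzene F3. Iodine–magnesium exchange (iPrMgCl·LiCl, THF, −40 °C), selective for iodide over bromide, followed by CuBr·SMe2 and 1-bromo-3-methylbut-2-ene, should alkylate at the primary carbon and give 1-bromo-2-(dimethoxymethyl)-4-(3-methylbut-2-enyl)-5-(triisopropylsilyloxy)benzene F4. Mild hydrolysis of the acetal (AcOH/THF/H2O) comes back to the route at 5.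

Step 9. The most likely failure is hydride attack at the ring carbonyl of the oxazolidinone, opening the auxiliary without releasing the chain, because the exocyclic carbonyl is flanked by an aryl group and by the silyloxy-bearing carbon; migration of the triethylsilyl group to the new primary alkoxide is a second risk. The fallback reduces before silylating. It sets out from 15: LiBH4 (THF, 0 °C) acting on the free aldol, where the neighbouring alkoxide assists delivery of hydride, should give (1R,2S)-1-[2-bromo-5-(3-methylbut-2-enyl)-4-(triisopropylsilyloxy)phenyl]-2-[3-(3-methylbut-2-enyl)-4-(triisopropylsilyloxy)phenyl]propane-1,3-diol F5. Double silylation (TESOTf, 2,6-lutidine) should give (1R,2S)-1-[2-bromo-5-(3-methylbut-2-enyl)-4-(triisopropylsilyloxy)phenyl]-2-[3-(3-methylbut-2-enyl)-4-(triisopropylsilyloxy)phenyl]-1,3-bis(triethylsilyloxy)propane F6. Brief treatment with pyridine-buffered HF·pyridine at 0 °C should remove the unhindered primary triethylsilyl group first and come back to the route at 17.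

Step 13. The most likely failure is partial loss of configuration at C3 by enolisation, if the fluoride is not fully buffered or if cleavage of the more hindered 4′-silyl ether is slow and the ketone stays long in the medium. The fallback removes the silyl groups while C4 is still an alcohol and oxidises last. It sets out from 19: TBAF (THF, 0 °C), harmless at this stage because no carbonyl flanks C3, should give (3S,4R)-3-[4-hydroxy-3-(3-methylbut-2-enyl)phenyl]-6-(3-methylbut-2-enyl)chromane-4,7-diol F7. Chemoselective oxidation of its benzylic C4 alcohol with activated MnO2 (EtOAc, rt), a neutral heterogeneous oxidant that usually spares simple phenols, comes back to the route at 21.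

Further compounds

F1 | step 10 | (2S,3R)-3-[5-(3-methylbut-2-enyl)-2-(4,4,5,5-tetramethyl-1,3,2-dioxaborolan-2-yl)-4-(triisopropylsilyloxy)phenyl]-2-[3-(3-methylbut-2-enyl)-4-(triisopropylsilyloxy)phenyl]-3-(triethylsilyloxy)propan-1-ol | CC(C)=CCc1cc([C@H]([C@@H](O[Si](CC)(CC)CC)c2cc(CC=C(C)C)c(O[Si](C(C)C)(C(C)C)C(C)C)cc2B2OC(C)(C)C(C)(C)O2)CO)ccc1O[Si](C(C)C)(C(C)C)C(C)C
F2 | step 10 | (2S,3R)-3-[2-hydroxy-5-(3-methylbut-2-enyl)-4-(triisopropylsilyloxy)phenyl]-2-[3-(3-methylbut-2-enyl)-4-(triisopropylsilyloxy)phenyl]-3-(triethylsilyloxy)propan-1-ol | CC(C)=CCc1cc([C@H]([C@@H](O[Si](CC)(CC)CC)c2cc(CC=C(C)C)c(O[Si](C(C)C)(C(C)C)C(C)C)cc2O)CO)ccc1O[Si](C(C)C)(C(C)C)C(C)C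
F3 | step 3 | 1-bromo-2-(dimethoxymethyl)-4-iodo-5-(triisopropylsilyloxy)benzene | COC(OC)c1cc(I)c(O[Si](C(C)C)(C(C)C)C(C)C)cc1Br
F4 | step 3 | 1-bromo-2-(dimethoxymethyl)-4-(3-methylbut-2-enyl)-5-(triisopropylsilyloxy)benzene | COC(OC)c1cc(CC=C(C)C)c(O[Si](C(C)C)(C(C)C)C(C)C)cc1Br
F5 | step 9 | (1R,2S)-1-[2-bromo-5-(3-methylbut-2-enyl)-4-(triisopropylsilyloxy)phenyl]-2-[3-(3-methylbut-2-enyl)-4-(triisopropylsilyloxy)phenyl]propane-1,3-diol | CC(C)=CCc1cc([C@H]([C@@H](O)c2cc(CC=C(C)C)c(O[Si](C(C)C)(C(C)C)C(C)C)cc2Br)CO)ccc1O[Si](C(C)C)(C(C)C)C(C)C
F6 | step 9 | (1R,2S)-1-[2-bromo-5-(3-methylbut-2-enyl)-4-(triisopropylsilyloxy)phenyl]-2-[3-(3-methylbut-2-enyl)-4-(triisopropylsilyloxy)phenyl]-1,3-bis(triethylsilyloxy)propane | CC(C)=CCc1cc([C@H]([C@@H](O[Si](CC)(CC)CC)c2cc(CC=C(C)C)c(O[Si](C(C)C)(C(C)C)C(C)C)cc2Br)CO[Si](CC)(CC)CC)ccc1O[Si](C(C)C)(C(C)C)C(C)C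
F7 | step 13 | (3S,4R)-3-[4-hydroxy-3-(3-methylbut-2-enyl)phenyl]-6-(3-methylbut-2-enyl)chromane-4,7-diol | CC(C)=CCc1cc([C@H]2COc3cc(O)c(CC=C(C)C)cc3[C@@H]2O)ccc1O
A1 | alternative 1 | 7-(tert-butyldimethylsilyloxy)-3-[4-(tert-butyldimethylsilyloxy)-3-(3-methylbut-2-enyl)phenyl]-2-methoxy-6-(3-methylbut-2-enyl)chroman-4-one (racemic, both C2 epimers) | COC1Oc2cc(O[Si](C)(C)C(C)(C)C)c(CC=C(C)C)cc2C(=O)C1c1ccc(O[Si](C)(C)C(C)(C)C)c(CC=C(C)C)c1
A2 | alternative 1 | 7-(tert-butyldimethylsilyloxy)-2,2-dimethyl-6-(3-methylbut-2-enyl)-4H-1,3-benzodioxin-4-one | CC1(C)OC(=O)c2cc(CC=C(C)C)c(O[Si](C)(C)C(C)(C)C)cc2O1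
A3 | alternative 1 | (E)-tert-butyl[4-(2-methoxyethenyl)-2-(3-methylbut-2-enyl)phenoxy]dimethylsilane | CO/C=C/c1ccc(O[Si](C)(C)C(C)(C)C)c(CC=C(C)C)c1
A4 | alternative 1 | 3-(tert-butyldimethylsilyloxy)-4-(3-methylbut-2-enyl)-6-(oxomethylidene)cyclohexa-2,4-dien-1-one | O=C=C1C(=O)C=C(O[Si](C)(C)C(C)(C)C)C(CC=C(C)C)=C1
A5 | alternative 1 | 7-(tert-butyldimethylsilyloxy)-3-[4-(tert-butyldimethylsilyloxy)-3-(3-methylbut-2-enyl)phenyl]-6-(3-methylbut-2-enyl)-4H-chromen-4-one | CC(C)=CCc1cc(-c2coc3cc(O[Si](C)(C)C(C)(C)C)c(CC=C(C)C)cc3c2=O)ccc1O[Si](C)(C)C(C)(C)C
A6 | alternative 2 | (3S)-7-(tert-butyldimethylsilyloxy)-3-[4-(tert-butyldimethylsilyloxy)-3-(3-methylbut-2-enyl)phenyl]-6-(3-methylbut-2-enyl)chroman-4-one | CC(C)=CCc1cc([C@H]2COc3cc(O[Si](C)(C)C(C)(C)C)c(CC=C(C)C)cc3C2=O)ccc1O[Si](C)(C)C(C)(C)C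
A7 | alternative 2 | 1-[4-(tert-butyldimethylsilyloxy)-2-methoxy-5-(3-methylbut-2-enyl)phenyl]-2-[4-(tert-butyldimethylsilyloxy)-3-(3-methylbut-2-enyl)phenyl]-2-diazoethan-1-one | COc1cc(O[Si](C)(C)C(C)(C)C)c(CC=C(C)C)cc1C(=O)C(=[N+]=[N-])c1ccc(O[Si](C)(C)C(C)(C)C)c(CC=C(C)C)c1
A8 | alternative 3 | (3S)-7-acetoxy-3-[4-acetoxy-3-(3-methylbut-2-enyl)phenyl]-6-(3-methylbut-2-enyl)chroman-4-one | CC(C)=CCc1cc([C@H]2COc3cc(OC(C)=O)c(CC=C(C)C)cc3C2=O)ccc1OC(C)=O
A9 | alternative 3 | 4-acetoxy-2-{2-[4-acetoxy-3-(3-methylbut-2-enyl)phenyl]-2-chloroethoxy}-5-(3-methylbut-2-enyl)benzoyl chloride (racemic) | CC(C)=CCc1cc(C(Cl)COc2cc(OC(C)=O)c(CC=C(C)C)cc2C(Cl)=O)ccc1OC(C)=O
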